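## Analysis of the target

Compound 17 is a coumestan (6H-benzofuro[3,2-c]chromen-6-one): benzene ring A (C1–C4, C4a, C11b) is fused to α-pyranone ring B (O5, C6=O), ring B shares the C6a=C11a bond with furan ring C (O11), and ring C is fused to phenolic ring D (C6b–C10a). A fifth ring, a 2,2-dimethyl-3,4-dihydro-2H-pyran, is fused across C1–C2 of ring A, with its oxygen on C1 and its benzylic CH2 on C2. Ring A is therefore a fully differentiated phloroglucinol: pyran oxygen at C1, methoxy at C3, lactone oxygen at C4a, carbon at C2 and C11b, hydrogen only at C4. Ring D carries the single free hydroxyl at C9. There is no stereocentre; apart from the CH2–CH2–CMe2 chain every skeletal atom is sp2, so the route should not create stereocentres that must later be erased. The sensitive points are the aryl lactone (opened by hydroxide or alkoxide), the electron-rich ring A with its open C4 position, and the need to tell the ring D phenol from the ring A phenol that becomes the pyran oxygen. The difficulty lies in placing three different oxygen substituents on ring A and in building the tetrasubstituted C6a=C11a bond convergently. The strategy rests on C11a: it is bonded only to C11b, C6a and O11, so it stands at the oxidation level of a ketone carbonyl and can be supplied as carbon monoxide 9 between a ring A aryl iodide and the α-carbon of a ring D lactone. Since C11b is flanked by two oxygen-bearing carbons (C1 and C4a), the mirror-symmetric iodide 4 is sufficient.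

## Retrosynthetic reasoning

**17 from 16.** The saturated C–C bond of the dihydropyran is traced back to the alkene of chromene 16, and the free 9-OH to its benzyl ether. One hydrogenation then saturates the ring and unmasks the phenol together. Keeping ring D protected until the last step is what allows the ring A hydroxyl to be the only free OH during the pyran annulation.

**16 from 14 (via 15), and 14 from 13.** The pyran is cut at C2–C(vinyl) and at O–CMe2. Forward, the 1,1-dimethylpropargyl ether 14 undergoes the aryl propargyl ether Claisen cascade. The cut is placed here because the hydroxyl on C1 of 13 has only one free ortho carbon, C2; the other ortho position is C11b. A cationic prenylation would have to choose between C2 and C4, whereas the sigmatropic route cannot reach C4.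

**13 from 10 (via 11 and 12).** Ring C is opened at O11–C11a and ring B at O5–C6. This leads to the 3-aroylbenzofuranone 10, in which the C6 carbonyl is still esterified by the ring D oxygen and C11a is a ketone. Forward, acid removes the two MOM groups to give 11. A freed ring A phenol takes over the lactone carbonyl from the ring D phenol, forming ring B in the 4-hydroxycoumarin 12. The released ring D phenol then condenses with C11a to form the furan. Both ring A phenols of 11 are equivalent, so the lactone swap has no regiochemical issue; whichever phenol does not lactonise becomes the C1 hydroxyl of 13.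

**10 from 4, 9 and 8 (key disconnection).** Both carbon–carbon bonds at C11a are cut, C11a–C11b and C6a–C11a. Ring A then arrives as aryl iodide 4, C11a as carbon monoxide 9, and C6, C6a and all of ring D as lactone 8. This completes the carbon skeleton in one step from two short fragments and installs C11a directly at the ketone level. The forward reaction needs CO insertion to precede aryl–enolate coupling and the enolate to be acylated at carbon.

**4 from 2 (via 3), and 2 from 1.** The C–I bond is traced to a lithiation between the two MOM ethers of 2, made from the symmetric resorcinol 1. The two acetal groups are the strongest directors on the ring and also the groups that the later acid step removes, so they serve twice.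

**8 from 6 (via 7), and 6 from 5.** The lactone C–O bond is cut to hydroxy acid 7, and its arylacetic acid chain is traced to the acetyl group of 5 through thioamide 6. The benzyl ether is already in place in 5, where the two ring D oxygens are differentiated. It should not be introduced after the lactone exists, because the lactone CH2 is about as acidic as a phenol and would compete as a carbon nucleophile in a benzylation.

## Alternatives that were turned down

**Alternative 1: oxygen analogue of the Fischer indole synthesis on a coumarin.**
- Disconnection: ring C is cut at C6a–C6b and O11–C11a. The precursor is A1, a 4-(aryloxyamino)coumarin that already holds rings A and B, the dihydropyran and the methoxy group.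
- Key step: under acid, the ene-hydroxylamine undergoes a [3,3] shift that forms C6a–C6b as the weak N–O bond breaks. After rearomatisation the new ring D phenol adds to C11a and the nitrogen is expelled, giving A2, the 9-O-benzyl ether of 17.
- For: it is metal-free and needs no gas. A2 is one hydrogenolysis from 17, so on the number of steps after the key step it is stronger than the chosen route, which needs four.
- Against: the 3-(benzyloxy)phenoxy group has two different ortho carbons. Only the one para to the benzyloxy group gives the 9-oxygenated pattern; the other gives the 7-isomer. A1 also requires a 4-hydroxycoumarin with the dihydropyran and methoxy group already placed on ring A, which brings back the unsymmetrical phloroglucinol problem. The amination at C4 is peri to the C5 ring oxygen, and simple N–O cleavage competes with the sigmatropic shift.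
- Comparison: the chosen route fixes the ring D connectivity in lactone 8, uses a symmetric ring A partner, forms both C–C bonds at C11a in one step, and is shorter overall.

**Alternative 2: lactone ring B closed at C11a–C11b by direct arylation.**
- Disconnection: only C11a–C11b is cut. The precursor is A3, the 2-iodoaryl ester of a benzofuran-3-carboxylic acid.
- Key step: zerovalent palladium (formed in situ with a trialkylphosphine and a carbonate base) inserts into the C–I bond. Concerted metalation–deprotonation at the benzofuran C2–H and reductive elimination close the six-membered lactone to give A4.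
- For: the step is intramolecular, belongs to a well-behaved reaction class and needs no CO. A4 differs from 13 only by one MOM group, so the endgames coincide. On the reliability of the key step itself this alternative is probably stronger.
- Against: A3 requires the two phenols of the iodoresorcinol to be differentiated (one acetal, one ester), a desymmetrisation that costs material and steps. Its aryl ester has an ortho-iodophenoxide as leaving group and must survive hot carbonate. Its acid half is a 3-carboxylated benzofuran, longer to make than lactone 8. The doubly ortho-substituted iodide is as slow in oxidative addition there as here.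
- Comparison: the chosen route keeps ring A symmetric until the acid step, takes C6 and ring D from a two-step lactone, and forms two bonds in the key step. The price is an intermolecular three-component reaction.

**Alternative 3: ring D ortho-quinone methide plus sulfonium ylide.**
- Disconnection: ring C is cut at C6a–C11a and O11–C11a in a [4+1] sense. The components are the ring A benzylic sulfonium salt A5 and the silyl-protected ring D α-bromo arylacetate A6.
- Key step: fluoride unmasks the phenol of A6 and bromide leaves to give the ester-bearing ortho-quinone methide, while carbonate forms the ylide of A5. Conjugate addition forms C6a–C11a, and the phenoxide displaces the sulfide at C11a to close ring C as the racemic trans-dihydrobenzofuran A7.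
- For: the conditions are the mildest of the four, with no transition metal and no gas, and ring C is closed in the key step with the dihydropyran already present.
- Against: C11a enters as an sp3 benzylic carbon, so two stereocentres are made that the target lacks. A dehydrogenation to the furan, MOM removal with lactonisation and a debenzylation must follow. A5 needs a fully regiodefined chroman with a benzylic leaving group on a very electron-rich ring, which is prone to solvolysis. The ester-substituted quinone methide can oligomerise.
- Comparison: the chosen route delivers C11a at the correct oxidation level, leaves no stereocentre to remove, and starts from much simpler fragments.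

Key step: step 5

Assumption: acetophenone 5 is taken as a purchasable compound, and carbon monoxide is carried as numbered reactant 9 because its carbon becomes C11a.

## Route

Step 1
Reactants: 1 5-methoxyresorcinol (5-methoxybenzene-1,3-diol)
Product: 2 1-methoxy-3,5-bis(methoxymethoxy)benzene
Conditions: MOMCl, iPr2NEt, CH2Cl2, 0 °C to rt
Reagents that add atoms: chloromethyl methyl ether (MOMCl), COCCl
Why: Williamson-type O-alkylation of both phenols by the reactive α-chloro ether under amine base; the methyl ether is inert. MOM is chosen because it directs the lithiation of step 2 and leaves under the acid that starts the ring-forming cascade of step 6.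

Step 2
Reactants: 2 1-methoxy-3,5-bis(methoxymethoxy)benzene
Product: 4 2-iodo-5-methoxy-1,3-bis(methoxymethoxy)benzene, via aryllithium 3 (not isolated)
Conditions: n-BuLi, THF, 0 °C; then I2, THF, −78 °C to rt
Reagents that add atoms: iodine, II
Why: Directed ortho-metalation: the C–H between the two chelating MOM ethers is removed in preference to the C–H next to the weaker methoxy director, and iodine traps aryllithium 3. The iodide then sits para to the methoxy group with identical protected oxygens on both sides.

Step 3
Reactants: 5 1-[4-(benzyloxy)-2-hydroxyphenyl]ethan-1-one
Product: 6 2-[4-(benzyloxy)-2-hydroxyphenyl]-1-(morpholin-4-yl)ethane-1-thione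
Conditions: S8, morpholine, 130 °C (neat)
Reagents that add atoms: sulfur, S1SSSSSSS1; morpholine, C1COCCN1
Why: Willgerodt–Kindler reaction: the enamine of the aryl methyl ketone is thiated and the oxidation level moves to the terminal carbon, giving the arylacetic thioamide. The benzyl ether and the chelated phenol are inert to amine and sulfur.

Step 4
Reactants: 6 2-[4-(benzyloxy)-2-hydroxyphenyl]-1-(morpholin-4-yl)ethane-1-thione
Product: 8 6-(benzyloxy)benzofuran-2(3H)-one, via hydroxy acid 7 (not isolated)
Conditions: NaOH, EtOH/H2O, reflux; aq. HCl to pH 1; then p-TsOH·H2O (cat.), toluene, reflux (Dean–Stark)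
Reagents that add atoms: sodium hydroxide, [Na+].[OH-]; water, O
Why: Hydroxide hydrolyses the thioamide to the carboxylate without touching the aryl benzyl ether. After acidification, hydroxy acid 7 closes by acid-catalysed intramolecular Fischer esterification (5-exo-trig, water removed azeotropically) to the five-membered aryl lactone.

Step 5
Reactants: 4 2-iodo-5-methoxy-1,3-bis(methoxymethoxy)benzene; 8 6-(benzyloxy)benzofuran-2(3H)-one; 9 carbon monoxide
Product: 10 6-(benzyloxy)-3-[4-methoxy-2,6-bis(methoxymethoxy)benzoyl]benzofuran-2(3H)-one (racemic, largely enolised)
Conditions: Pd(OAc)2 (5 mol %), Xantphos, MgCl2, Et3N, CO (1 atm), 1,4-dioxane, 80 °C; then cold dilute aq. citric acid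
Reagents that add atoms: none
Why: Zerovalent palladium, formed in situ from Pd(OAc)2 and Xantphos, adds oxidatively to the C–I bond of 4 to give an arylpalladium iodide crowded by the two ortho MOM ethers, and migratory insertion of CO 9 relieves that crowding and forms C11a–C11b in an aroylpalladium species (divalent palladium). MgCl2 and Et3N soft-enolise lactone 8, whose CH2 has malonate-like acidity, and the magnesium-bound enolate is acylated at carbon by the aroylpalladium, either through a palladium C-enolate and reductive elimination or by direct acyl transfer, forming C6a–C11a and regenerating zerovalent palladium. The closest known reaction type is the palladium/Xantphos carbonylative α-arylation of ketones, malonates, other 1,3-dicarbonyl compounds and 2-oxindoles with aryl iodides under MgCl2/Et3N; the benzofuranone is the oxygen counterpart of the oxindole case. No ring is closed. The one new sp3 centre, C3 of the lactone, lies between two carbonyl groups, is largely enolised and is planarised in step 6, so it forms racemic and needs no control. Carbonylative rather than direct coupling is secured by the doubly ortho-substituted aryl group, which speeds CO insertion and slows aryl–enolate reductive elimination, and by the wide-bite-angle ligand. C- rather than O-acylation is secured by the chelated magnesium enolate and by the product being held as a stable magnesium β-keto-lactone enolate, to which any O-acyl isomer can transfer its acyl group. The MOM ethers, the benzyl ether and the aryl lactone tolerate Et3N at 80 °C and the brief cold acid quench.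

Step 6
Reactants: 10 6-(benzyloxy)-3-[4-methoxy-2,6-bis(methoxymethoxy)benzoyl]benzofuran-2(3H)-one
Product: 13 9-(benzyloxy)-1-hydroxy-3-methoxycoumestan, via bis-phenol 11 (not isolated), via 4-hydroxycoumarin 12 (not isolated)
Conditions: HCl (1.25 M in MeOH), THF, 50 °C; then evaporate; p-TsOH·H2O (cat.), toluene, reflux (Dean–Stark)
Reagents that add atoms: none
Why: Acid-catalysed acetal exchange with methanol removes both MOM groups; either of the two equivalent ring A phenols of 11 attacks the aryl lactone carbonyl (6-exo-trig transesterification, ring D phenoxide leaving) to give the vinylogous acid 12, and any lactone methanolysis only gives a β-keto ester that closes to the same 12. Hot p-TsOH then drives 5-exo addition of the released ring D phenol to C4 of the coumarin (C11a) and loss of water to the aromatic furan, the usual cyclodehydration of 3-(2-hydroxyaryl)-4-hydroxycoumarins to coumestans. The benzyl ether should tolerate catalytic sulfonic acid in toluene.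

Step 7
Reactants: 13 9-(benzyloxy)-1-hydroxy-3-methoxycoumestan
Product: 14 9-(benzyloxy)-3-methoxy-1-[(2-methylbut-3-yn-2-yl)oxy]coumestan
Conditions: 3-chloro-3-methylbut-1-yne, DBU, CuCl2·2H2O (cat.), MeCN, 0 °C to rt
Reagents that add atoms: 3-chloro-3-methylbut-1-yne, CC(C)(Cl)C#C
Why: Copper-catalysed propargylic substitution through a copper acetylide O-alkylates even hindered phenols with the tertiary chloride. Compound 13 has a single hydroxyl, so no site selectivity is needed, and DBU in MeCN does not open the coumarin lactone.

Step 8
Reactants: 14 9-(benzyloxy)-3-methoxy-1-[(2-methylbut-3-yn-2-yl)oxy]coumestan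
Product: 16 9-(benzyloxy)-3-methoxy-1,2-(2,2-dimethyl-2H-pyrano)coumestan (pyran oxygen on C1), via allenyl phenol 15 (not isolated)
Conditions: N,N-diethylaniline, 180 °C
Reagents that add atoms: none
Why: Aryl propargyl ether Claisen cascade: the [3,3] shift can only go to C2 because the other ortho carbon, C11b, is quaternary. Tautomerisation to allenyl phenol 15, a 1,5-hydrogen shift and oxa-6π electrocyclisation then give the 2,2-dimethyl-2H-chromene.

Step 9
Reactants: 16 9-(benzyloxy)-3-methoxy-1,2-(2,2-dimethyl-2H-pyrano)coumestan
Product: 17 9-hydroxy-3-methoxy-1,2-(2,2-dimethyl-3,4-dihydro-2H-pyrano)coumestan (target CNP0304440.0)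
Conditions: H2 (1 atm), 10% Pd/C, EtOAc/THF, rt
Reagents that add atoms: none
Why: Heterogeneous hydrogenation saturates the cis-disubstituted chromene alkene and hydrogenolyses the benzyl ether in one operation. The tetrasubstituted, aromatic C6a=C11a bond and the lactone are not reduced at 1 atm and rt.

## Compound list

1 | 5-methoxyresorcinol (5-methoxybenzene-1,3-diol) | COc1cc(O)cc(O)c1 | starting material
2 | 1-methoxy-3,5-bis(methoxymethoxy)benzene | COCOc1cc(OC)cc(OCOC)c1 | intermediate
3 | [4-methoxy-2,6-bis(methoxymethoxy)phenyl]lithium | [Li]c1c(OCOC)cc(OC)cc1OCOC | intermediate
4 | 2-iodo-5-methoxy-1,3-bis(methoxymethoxy)benzene | COCOc1cc(OC)cc(OCOC)c1I | intermediate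
5 | 1-[4-(benzyloxy)-2-hydroxyphenyl]ethan-1-one | CC(=O)c1ccc(OCc2ccccc2)cc1O | starting material
6 | 2-[4-(benzyloxy)-2-hydroxyphenyl]-1-(morpholin-4-yl)ethane-1-thione | S=C(Cc1ccc(OCc2ccccc2)cc1O)N1CCOCC1 | intermediate
7 | [4-(benzyloxy)-2-hydroxyphenyl]acetic acid | OC(=O)Cc1ccc(OCc2ccccc2)cc1O | intermediate
8 | 6-(benzyloxy)benzofuran-2(3H)-one | O=C1Cc2ccc(OCc3ccccc3)cc2O1 | intermediate
9 | carbon monoxide | [C-]#[O+] | starting material
10 | 6-(benzyloxy)-3-[4-methoxy-2,6-bis(methoxymethoxy)benzoyl]benzofuran-2(3H)-one (racemic, enolisable) | O=C1Oc2cc(OCc3ccccc3)ccc2C1C(=O)c1c(OCOC)cc(OC)cc1OCOC | intermediate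
11 | 6-(benzyloxy)-3-(2,6-dihydroxy-4-methoxybenzoyl)benzofuran-2(3H)-one (racemic, enolisable) | O=C1Oc2cc(OCc3ccccc3)ccc2C1C(=O)c1c(O)cc(OC)cc1O | intermediate
12 | 3-[4-(benzyloxy)-2-hydroxyphenyl]-4,5-dihydroxy-7-methoxy-2H-chromen-2-one | COc1cc(O)c2c(c1)oc(=O)c(-c1ccc(OCc3ccccc3)cc1O)c2O | intermediate
13 | 9-(benzyloxy)-1-hydroxy-3-methoxycoumestan (9-(benzyloxy)-1-hydroxy-3-methoxy-6H-benzofuro[3,2-c]chromen-6-one) | COc1cc(O)c2c(c1)oc(=O)c1c3ccc(OCc4ccccc4)cc3oc21 | intermediate
14 | 9-(benzyloxy)-3-methoxy-1-[(2-methylbut-3-yn-2-yl)oxy]coumestan | COc1cc(OC(C)(C)C#C)c2c(c1)oc(=O)c1c3ccc(OCc4ccccc4)cc3oc21 | intermediate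
15 | 9-(benzyloxy)-1-hydroxy-3-methoxy-2-(3-methylbuta-1,2-dien-1-yl)coumestan | COc1cc2oc(=O)c3c4ccc(OCc5ccccc5)cc4oc3c2c(O)c1C=C=C(C)C | intermediate
16 | 9-(benzyloxy)-3-methoxy-1,2-(2,2-dimethyl-2H-pyrano)coumestan (pyran oxygen on C1, CH=CH on C2) | COc1cc2oc(=O)c3c4ccc(OCc5ccccc5)cc4oc3c2c2c1C=CC(C)(C)O2 | intermediate
17 | 9-hydroxy-3-methoxy-1,2-(2,2-dimethyl-3,4-dihydro-2H-pyrano)coumestan (pyran oxygen on C1, CH2 on C2) | COc1cc2oc(=O)c3c4ccc(O)cc4oc3c2c2c1CCC(C)(C)O2 | target

## Step count and risks

Total step count: 9. Longest linear sequence: 7 steps (1 → 2 → 4 → 10 → 13 → 14 → 16 → 17; the branch from 5 through 6 and 8 is equally long).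

**Step 5 (key step).**
- What may go wrong: oxidative addition into the electron-rich, doubly ortho-substituted C–I bond may be slow, so that catalyst decay or hydrodeiodination takes over. The enolate may couple with the aryl group before CO inserts. The enolate may be acylated at oxygen, or lactone 8 may self-condense under the base.
- Fallback, from 2 and 8, returning at 10: arene 2 is lithiated as in step 2 and aryllithium 3 is quenched with CO2 instead of iodine, giving 4-methoxy-2,6-bis(methoxymethoxy)benzoic acid F1. The acid is converted under neutral conditions (1-chloro-N,N,2-trimethylprop-1-en-1-amine, CH2Cl2, 0 °C, so that no HCl reaches the MOM ethers) into 4-methoxy-2,6-bis(methoxymethoxy)benzoyl chloride F2. F2 C-acylates lactone 8 under MgCl2/Et3N in MeCN at 0 °C (soft-enolisation Claisen-type acylation) to give 10. The same two bonds at C11a are made one at a time with stoichiometric reagents, and CO2 replaces CO as the source of C11a.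

**Step 6.**
- What may go wrong: the cyclodehydration may stall at the 4-hydroxycoumarin stage. Prolonged hot acid may cleave or migrate the benzyl group. Methanol may cleave the β-keto lactone in a retro-Claisen sense before ring A has lactonised.
- Fallback, from 10, returning at 13: only the HCl/MeOH stage is run and 12 is isolated. Its most acidic hydroxyl, the 4-OH, is sulfonylated (TsCl, Et3N, CH2Cl2, 0 °C) to 3-[4-(benzyloxy)-2-hydroxyphenyl]-5-hydroxy-7-methoxy-2-oxo-2H-chromen-4-yl 4-methylbenzenesulfonate F3. K2CO3 in DMF at rt then lets the ring D phenoxide displace the sulfonate at C4 by addition–elimination, closing the furan to 13 without strong acid or heat.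

**Step 7 (and the thermal step 8 that depends on it).**
- What may go wrong: O-alkylation of the hindered C1 hydroxyl may be slow and elimination of the tertiary chloride may consume the reagent. In step 8 the long heating may cause decomposition.
- Fallback, from 13, returning at 16 and bypassing 14 and 15: 13 is condensed with 3-methylbut-2-enal (ethylenediammonium diacetate cat., toluene, reflux). This is a Knoevenagel-type attack of the activated C2 (ortho to the hydroxyl and to the methoxy group, para to the lactone oxygen) on the iminium ion, followed by dehydration and oxa-6π electrocyclisation to the chromene. No new intermediate is isolated.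

**Step 2.**
- What may go wrong: some deprotonation may occur at the carbon between a MOM ether and the methoxy group, which would give the wrong ring A substitution pattern after coupling.
- Fallback, from 1, returning at 4: the free resorcinol 1 is iodinated first (I2, NaHCO3, H2O/THF, 0 °C), where the phenoxide-directed substitution favours the carbon between the two hydroxyls as with resorcinol itself, giving 2-iodo-5-methoxybenzene-1,3-diol F4. Bis-MOM protection (MOMCl, iPr2NEt, CH2Cl2) then gives 4.

## Further compounds

F1 | step 5 | 4-methoxy-2,6-bis(methoxymethoxy)benzoic acid | COCOc1cc(OC)cc(OCOC)c1C(=O)O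
F2 | step 5 | 4-methoxy-2,6-bis(methoxymethoxy)benzoyl chloride | COCOc1cc(OC)cc(OCOC)c1C(=O)Cl
F3 | step 6 | 3-[4-(benzyloxy)-2-hydroxyphenyl]-5-hydroxy-7-methoxy-2-oxo-2H-chromen-4-yl 4-methylbenzenesulfonate | COc1cc(O)c2c(c1)oc(=O)c(-c1ccc(OCc3ccccc3)cc1O)c2OS(=O)(=O)c1ccc(C)cc1
F0 | step 7 | none | none
F4 | step 2 | 2-iodo-5-methoxybenzene-1,3-diol | COc1cc(O)c(I)c(O)c1
A1 | alternative 1 | 4-{[3-(benzyloxy)phenoxy]amino}-7-methoxycoumarin bearing a 2,2-dimethyl-3,4-dihydro-2H-pyran ring fused at C5–C6 (ring oxygen on C5) | COc1cc2oc(=O)cc(NOc3cccc(OCc4ccccc4)c3)c2c2c1CCC(C)(C)O2
A2 | alternative 1 | 9-O-benzyl ether of 17 | COc1cc2oc(=O)c3c4ccc(OCc5ccccc5)cc4oc3c2c2c1CCC(C)(C)O2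
A3 | alternative 2 | 2-iodo-5-methoxy-3-(methoxymethoxy)phenyl 6-(benzyloxy)benzofuran-3-carboxylate | COCOc1cc(OC)cc(OC(=O)c2coc3cc(OCc4ccccc4)ccc23)c1I
A4 | alternative 2 | 9-(benzyloxy)-3-methoxy-1-(methoxymethoxy)coumestan | COCOc1cc(OC)cc2oc(=O)c3c4ccc(OCc5ccccc5)cc4oc3c12
A5 | alternative 3 | {[5-methoxy-7-(methoxymethoxy)-2,2-dimethylchroman-8-yl]methyl}dimethylsulfonium bromide | C[S+](C)Cc1c(OCOC)cc(OC)c2CCC(C)(C)Oc12.[Br-]
A6 | alternative 3 | ethyl bromo{4-(benzyloxy)-2-[(tert-butyldimethylsilyl)oxy]phenyl}acetate (racemic) | CCOC(=O)C(Br)c1ccc(OCc2ccccc2)cc1O[Si](C)(C)C(C)(C)C
A7 | alternative 3 | ethyl trans-6-(benzyloxy)-2-[5-methoxy-7-(methoxymethoxy)-2,2-dimethylchroman-8-yl]-2,3-dihydrobenzofuran-3-carboxylate (racemic, relative configuration shown) | CCOC(=O)[C@H]1[C@H](c2c(OCOC)cc(OC)c3CCC(C)(C)Oc23)Oc2cc(OCc3ccccc3)ccc21
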